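**Strategy.** Ring B (C5–C6–C7–C8–C9–C10) is treated as a Diels–Alder cyclohexene: the exocyclic C8 methylene is a masked ketone, so C7=C8(OSi)–C9=C10 becomes a 2-silyloxydiene and C5=C6 a sulfone-activated dienophile, joined through C1–C4 of ring A. One intramolecular [4+2] reaction of an open-chain 1,3,9-decatriene closes rings A and B together (bonds C5–C10 and C6–C7), sets the trans ring fusion with the C10 quaternary methyl under control of the C3 silyl ether, and leaves a regiodefined C8 enol ether for benzylation at C9. The epoxyquinol is then grown from the attached arene by dearomatisation, hydroxyl-directed epoxidation and reduction.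

Key step: step 7

Remark: drimane numbering (C1–C15) is used for the decalin and C1′–C6′ for the oxygenated ring (C1′ bears C11); Ar = 5-methoxy-2-(triisopropylsilyloxy)-4-[(triisopropylsilyloxy)methyl]phenyl; compounds 1, 14 and 32 are taken as commercial.

**Step 1**
Reactants: 1 pent-4-yn-1-ol
Product: 3 (E)-5-iodo-4-methylpent-4-en-1-ol, via alkenylalane 2 (not isolated)
Conditions: Me3Al (3 equiv), Cp2ZrCl2 (0.25 equiv), CH2Cl2, 0 → 23 °C; then I2, THF, −30 → 0 °C
Reagents that add atoms: trimethylaluminium C[Al](C)C; iodine II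
Why: Negishi zirconium-catalysed syn-carboalumination puts methyl on the internal alkyne carbon with aluminium cis to it, and iodinolysis with retention gives the (E)-vinyl iodide that fixes the later C9=C10 geometry.

**Step 2**
Reactants: 3 (E)-5-iodo-4-methylpent-4-en-1-ol
Product: 4 (E)-5-iodo-4-methylpent-4-enal
Conditions: Dess–Martin periodinane, NaHCO3, CH2Cl2, 0 → 23 °C
Reagents that add atoms: none
Why: Dess–Martin oxidation of the primary alcohol stops at the aldehyde and leaves the vinyl iodide untouched.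

**Step 3**
Reactants: 4 (E)-5-iodo-4-methylpent-4-enal
Product: 6 (4S,7E)-8-iodo-3,3,7-trimethylocta-1,7-dien-4-ol, via borinate 5 (not isolated)
Conditions: (+)-Ipc2BH [from (−)-α-pinene], 3-methylbuta-1,2-diene, THF, −25 °C; then 4, −78 °C; NaOH, H2O2
Reagents that add atoms: 3-methylbuta-1,2-diene CC(C)=C=C, transferred as B-(3-methylbut-2-enyl)bis(isopinocampheyl)borane CC(C)=CCB([C@H]1C[C@H]2C[C@@H]([C@@H]1C)C2(C)C)[C@H]1C[C@H]2C[C@@H]([C@@H]1C)C2(C)C
Why: Brown asymmetric reverse prenylboration proceeds through a closed chair transition state with allylic transposition, creating the gem-dimethyl carbon (future C4) and vinyl group (future C5=C6), and the isopinocampheyl groups from (−)-α-pinene are expected to direct attack to the Re face to give the (S)-carbinol (future C3).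

**Step 4**
Reactants: 6 (4S,7E)-8-iodo-3,3,7-trimethylocta-1,7-dien-4-ol
Product: 8 (1E,4S,7E)-8-iodo-3,3,7-trimethyl-1-(phenylsulfonyl)octa-1,7-dien-4-ol, via iodosulfone 7 (not isolated)
Conditions: PhSO2Na, I2, NaOAc, EtOAc–H2O, 23 °C, light; then DBU, MeCN, 0 → 23 °C
Reagents that add atoms: sodium benzenesulfinate [Na+].[O-]S(=O)c1ccccc1
Why: Radical iodosulfonylation adds the sulfonyl radical to the terminal CH2 of the monosubstituted alkene (the hindered vinyl iodide should not compete), and E1cB loss of HI, possible only toward the sulfone because the neighbouring carbon is quaternary, gives the (E)-vinyl sulfone.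

**Step 5**
Reactants: 8 (1E,4S,7E)-8-iodo-3,3,7-trimethyl-1-(phenylsulfonyl)octa-1,7-dien-4-ol
Product: 10 (3E,7S,9E)-7-hydroxy-4,8,8-trimethyl-10-(phenylsulfonyl)deca-3,9-dien-2-one, via ethoxydiene 9 (not isolated)
Conditions: tributyl(1-ethoxyvinyl)stannane, Pd(PPh3)4 (5 mol%), CuI (10 mol%), DMF, 60 °C; then 5% aq. oxalic acid, THF, 0 °C
Reagents that add atoms: tributyl(1-ethoxyvinyl)stannane CCCC[Sn](CCCC)(CCCC)C(=C)OCC; water O
Why: Stille coupling proceeds with retention at the vinyl iodide and mild enol ether hydrolysis unmasks the (E)-methyl enone, cold weak acid being chosen so that the hindered hydroxyl does not add to the β,β-disubstituted enone.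

**Step 6**
Reactants: 10 (3E,7S,9E)-7-hydroxy-4,8,8-trimethyl-10-(phenylsulfonyl)deca-3,9-dien-2-one
Product: 11 (3E,7S,9E)-4,8,8-trimethyl-10-(phenylsulfonyl)-2,7-bis(triethylsilyloxy)deca-1,3,9-triene
Conditions: TESOTf (2.5 equiv), Et3N (4 equiv), CH2Cl2, −78 → 0 °C
Reagents that add atoms: triethylsilyl trifluoromethanesulfonate CC[Si](CC)(CC)OS(=O)(=O)C(F)(F)F
Why: Soft enolisation silylates the carbinol and deprotonates the O-silylated enone at the kinetic α′-methyl group, giving the cross-conjugated 2-silyloxydiene without changing the C9=C10 geometry or the vinyl sulfone, which has no γ-hydrogen.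

**Step 7**
Reactants: 11 (3E,7S,9E)-4,8,8-trimethyl-10-(phenylsulfonyl)-2,7-bis(triethylsilyloxy)deca-1,3,9-triene
Product: 12 6α-(phenylsulfonyl)-3β,8-bis(triethylsilyloxy)-11,12-dinordrim-8-ene (5α-H, 10β-methyl)
Conditions: PhMe (0.01 M), BHT (cat.), Et3N (cat.), 150 °C, sealed tube, 36 h
Reagents that add atoms: none
Why: This is a concerted thermal [π4s+π2s] cycloaddition of the electron-rich 2-silyloxydiene (C7=C8–C9=C10) with the (E)-vinyl sulfone (C5=C6), a type 1 intramolecular Diels–Alder reaction of a 1,3,9-decatriene whose closest known relatives are sulfone- and nitro-activated decatriene cyclisations and additions of 2-silyloxy-4-methylpenta-1,3-diene. Ring A closes as a six-membered ring through the four-carbon tether in the fused mode (bond C5–C10), and ring B is the cyclohexene of the cycloaddition itself (bonds C5–C10 and C6–C7). The trans fusion (10β-methyl, 5α-H) should follow from the (E)-C9=C10 geometry (tether outside, methyl inside) together with the transition state that holds the sulfone endo and the tether anti in a chair-like fold, and the (E)-dienophile then places the sulfone at C6α. The absolute sense is relayed from C3, because the (S)-triethylsilyloxy group should prefer the equatorial site of the chair-like tether and so select the diene face leading to the natural 5α,10β series with a 3β-silyloxy group. The step needs endo/exo (trans versus cis fusion) and π-facial selectivity, the first secured by the sulfone and the gem-dimethyl group beside the dienophile, the second by the C3 stereocentre, with minor diastereomers to be removed by chromatography. Regiochemistry is enforced by the tether, and the product keeps the C8=C9 silyl enol ether that defines the later enolate.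

**Step 8**
Reactants: 12 6α-(phenylsulfonyl)-3β,8-bis(triethylsilyloxy)-11,12-dinordrim-8-ene
Product: 13 3β,8-bis(triethylsilyloxy)-11,12-dinordrim-8-ene
Conditions: lithium naphthalenide (3 equiv), THF, −78 °C, 10 min; MeOH quench
Reagents that add atoms: none
Why: Single-electron reductive desulfonylation cleaves the alkyl C–S bond and the carbanion is protonated on quenching, the cold aprotic conditions preserving the silyl enol ether, whose hydrolysis would give a β-sulfonyl ketone prone to elimination.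

**Step 9**
Reactants: 14 2,5-dimethoxyterephthalaldehyde
Product: 15 2-hydroxy-5-methoxyterephthalaldehyde
Conditions: BCl3 (1.05 equiv), CH2Cl2, −78 → 0 °C; H2O
Reagents that add atoms: none
Why: Chelation-assisted Lewis acid demethylation cleaves one methoxy group ortho to a formyl group, and the aryloxyboron chelate formed should slow a second cleavage, so the two oxygens of the future quinone become different.

**Step 10**
Reactants: 15 2-hydroxy-5-methoxyterephthalaldehyde
Product: 16 2-hydroxy-4-(hydroxymethyl)-5-methoxybenzaldehyde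
Conditions: NaBH4 (0.3 equiv), NaOH (1.1 equiv), MeOH–H2O, −10 °C; AcOH
Reagents that add atoms: none
Why: Chemoselective borohydride reduction is expected because in the phenoxide the formyl group ortho to O− is a deactivated vinylogous carboxylate, so hydride adds to the other formyl group.

**Step 11**
Reactants: 16 2-hydroxy-4-(hydroxymethyl)-5-methoxybenzaldehyde
Product: 17 5-methoxy-2-(triisopropylsilyloxy)-4-[(triisopropylsilyloxy)methyl]benzaldehyde
Conditions: TIPSOTf (2.3 equiv), 2,6-lutidine, CH2Cl2, 0 °C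
Reagents that add atoms: triisopropylsilyl trifluoromethanesulfonate CC(C)[Si](C(C)C)(C(C)C)OS(=O)(=O)C(F)(F)F
Why: Silylation of phenol and primary alcohol gives ethers stable to organolithium, ylide and mild acid but labile to fluoride.

**Step 12**
Reactants: 17 5-methoxy-2-(triisopropylsilyloxy)-4-[(triisopropylsilyloxy)methyl]benzaldehyde
Product: 18 {5-methoxy-2-(triisopropylsilyloxy)-4-[(triisopropylsilyloxy)methyl]phenyl}methanol
Conditions: DIBAL-H, CH2Cl2, −78 °C; Rochelle salt
Reagents that add atoms: none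
Why: Hydride reduction of the aldehyde at low temperature passes through an aluminium alkoxide, which should prevent phenol-to-benzylic silyl migration.

**Step 13**
Reactants: 18 {5-methoxy-2-(triisopropylsilyloxy)-4-[(triisopropylsilyloxy)methyl]phenyl}methanol
Product: 19 1-(bromomethyl)-5-methoxy-2-(triisopropylsilyloxy)-4-[(triisopropylsilyloxy)methyl]benzene (ArCH2Br)
Conditions: CBr4, PPh3, CH2Cl2, 0 °C
Reagents that add atoms: carbon tetrabromide BrC(Br)(Br)Br
Why: Appel bromination converts the benzylic alcohol to the bromide under neutral conditions that keep both silyl ethers.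

**Step 14**
Reactants: 13 3β,8-bis(triethylsilyloxy)-11,12-dinordrim-8-ene; 19 ArCH2Br
Product: 22 11-Ar-3β-(triethylsilyloxy)-12-nordriman-8-one (9β-CH2Ar), via lithium enolate 20 (not isolated), via 9-epi ketone 21 (not isolated)
Conditions: MeLi (1.05 equiv), THF, 0 → 23 °C; then 19, HMPA, −78 → 0 °C; then DBU, THF, 50 °C
Reagents that add atoms: none
Why: Regiospecific enolate generation from the silyl enol ether and SN2 benzylation at C9 (expected axial, anti to the 10β-methyl) are followed by base equilibration through the enol to the more stable equatorial 9β-arylmethyl ketone, which sets C9.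

**Step 15**
Reactants: 22 11-Ar-3β-(triethylsilyloxy)-12-nordriman-8-one
Product: 23 11-Ar-3β-(triethylsilyloxy)drim-8(12)-ene
Conditions: Ph3PCH3Br, NaHMDS, THF, 65 °C
Reagents that add atoms: methyltriphenylphosphonium bromide C[P+](c1ccccc1)(c1ccccc1)c1ccccc1.[Br-]
Why: Wittig methylenation of the hindered C8 ketone installs the exocyclic C8=C12 alkene, and any α-epimerisation by the ylide only returns the more stable 9β ketone.

**Step 16**
Reactants: 23 11-Ar-3β-(triethylsilyloxy)drim-8(12)-ene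
Product: 24 11-Ar-drim-8(12)-en-3β-ol
Conditions: PPTS, MeOH–CH2Cl2, 40 °C
Reagents that add atoms: none
Why: Mild acid methanolysis removes the secondary triethylsilyl ether while the aryl and primary triisopropylsilyl ethers and the exocyclic alkene should be unaffected.

**Step 17**
Reactants: 24 11-Ar-drim-8(12)-en-3β-ol
Product: 25 11-Ar-drim-8(12)-en-3-one
Conditions: Dess–Martin periodinane, NaHCO3, CH2Cl2, 23 °C
Reagents that add atoms: none
Why: Dess–Martin oxidation gives the C3 ketone, erasing the stereocentre that served as control element so that it can be reset.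

**Step 18**
Reactants: 25 11-Ar-drim-8(12)-en-3-one
Product: 26 11-Ar-drim-8(12)-en-3α-ol
Conditions: L-Selectride, THF, −78 °C; aq. NH4Cl
Reagents that add atoms: none
Why: The bulky trialkylborohydride should attack the 4,4-dimethyl-3-ketone from the equatorial direction and give the axial 3α-alcohol (3R), as is usual for 3-oxo-4,4-dimethyl terpenoids.

**Step 19**
Reactants: 26 11-Ar-drim-8(12)-en-3α-ol
Product: 27 11-[2-hydroxy-4-(hydroxymethyl)-5-methoxyphenyl]drim-8(12)-en-3α-ol
Conditions: TBAF (2.5 equiv), THF, 0 → 23 °C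
Reagents that add atoms: none
Why: Fluoride cleaves both triisopropylsilyl ethers and frees the phenol and the benzylic alcohol.

**Step 20**
Reactants: 27 11-[2-hydroxy-4-(hydroxymethyl)-5-methoxyphenyl]drim-8(12)-en-3α-ol
Product: 28 2-(3α-hydroxydrim-8(12)-en-11-yl)-5-(hydroxymethyl)-4,4-dimethoxycyclohexa-2,5-dien-1-one
Conditions: PhI(OAc)2, MeOH, 0 °C
Reagents that add atoms: methanol CO
Why: Oxidative dearomatisation of the p-methoxyphenol is trapped by methanol para to oxygen, so the phenol carbon (C6′) becomes the dienone carbonyl and C3′ the dimethyl ketal.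

**Step 21**
Reactants: 28 2-(3α-hydroxydrim-8(12)-en-11-yl)-5-(hydroxymethyl)-4,4-dimethoxycyclohexa-2,5-dien-1-one
Product: 29 (1S,6R)-1-(3α-hydroxydrim-8(12)-en-11-yl)-4-(hydroxymethyl)-5,5-dimethoxy-7-oxabicyclo[4.1.0]hept-3-en-2-one
Conditions: Ph3COOH, NaHMDS, diisopropyl tartrate [enantiomer giving (1S,6R)-29], 4 Å MS, PhMe, −40 °C
Reagents that add atoms: trityl hydroperoxide OOC(c1ccccc1)(c1ccccc1)c1ccccc1
Why: In this tartrate-mediated, hydroxyl-directed Weitz–Scheffer epoxidation the sodium alkoxide of the C4′ hydroxymethyl should deliver the peroxide across the ketal carbon to C2′ of the α-alkylated enone (the other β-carbon, C4′, is fully substituted), and the face is reagent-controlled by the tartrate, whose sense of induction is not assigned in advance.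

**Step 22**
Reactants: 29 epoxy ketal
Product: 30 (1S,6R)-1-(3α-hydroxydrim-8(12)-en-11-yl)-4-(hydroxymethyl)-7-oxabicyclo[4.1.0]hept-3-ene-2,5-dione
Conditions: montmorillonite K10, wet CH2Cl2, 23 °C
Reagents that add atoms: water O
Why: Ketal hydrolysis on a mild solid acid unmasks the C3′ carbonyl and should neither open the epoxide nor isomerise the exocyclic alkene.

**Step 23**
Reactants: 30 epoxy enedione
Product: 31 (1S,5R,6S)-5-hydroxy-1-(3α-hydroxydrim-8(12)-en-11-yl)-4-(hydroxymethyl)-7-oxabicyclo[4.1.0]hept-3-en-2-one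
Conditions: DIBAL-H (3 equiv), THF, −78 °C; Rochelle salt
Reagents that add atoms: none
Why: The aluminium alkoxide of the C4′ hydroxymethyl should direct 1,2-reduction to the neighbouring C3′ carbonyl (C6′ is shielded by the quaternary C1′), and hydride is expected on the epoxide face, opposite the C1′ side chain and assisted by aluminium coordination to the epoxide oxygen, giving the alcohol anti to the epoxide.

**Step 24**
Reactants: 32 (S)-3-hydroxybutanoic acid
Product: 34 (S)-3-(tert-butyldimethylsilyloxy)butanoic acid, via silyl ester 33 (not isolated)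
Conditions: TBSCl (2.3 equiv), imidazole, DMF, 23 °C; then AcOH–THF–H2O
Reagents that add atoms: tert-butyldimethylsilyl chloride CC(C)(C)[Si](C)(C)Cl
Why: Silylation of hydroxyl and carboxyl groups followed by selective hydrolysis of the labile silyl ester gives the O-protected acid with the chiral-pool stereocentre untouched.

**Step 25**
Reactants: 31 epoxyquinol triol; 34 (S)-3-(tert-butyldimethylsilyloxy)butanoic acid
Product: 35 O-TBS-neomacrophorin III (silyl ether at the side-chain hydroxyl)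
Conditions: EDC·HCl (1.1 equiv), DMAP (0.1 equiv), CH2Cl2, −20 °C
Reagents that add atoms: none
Why: Steglich esterification with the acid as limiting partner should acylate the primary allylic alcohol much faster than the secondary C3′ carbinol or the hindered axial C3 hydroxyl.

**Step 26**
Reactants: 35 O-TBS-neomacrophorin III
Product: 36 neomacrophorin III
Conditions: HF·pyridine, THF–pyridine, 0 → 23 °C
Reagents that add atoms: none
Why: Buffered fluoride desilylation frees the side-chain secondary alcohol and should not harm the epoxy enone, the ester or the exocyclic alkene.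

**Compound list**

1 | pent-4-yn-1-ol | C#CCCCO | starting material
2 | dimethylaluminium alkoxide of (E)-5-(dimethylalumanyl)-4-methylpent-4-en-1-ol | C[Al](C)OCCC/C(C)=C/[Al](C)C | intermediate
3 | (E)-5-iodo-4-methylpent-4-en-1-ol | OCCC/C(C)=C/I | intermediate
4 | (E)-5-iodo-4-methylpent-4-enal | O=CCC/C(C)=C/I | intermediate
5 | bis(isopinocampheyl)borinate of 6 | I/C=C(C)/CC[C@H](OB([C@H]1C[C@H]2C[C@@H]([C@@H]1C)C2(C)C)[C@H]1C[C@H]2C[C@@H]([C@@H]1C)C2(C)C)C(C)(C)C=C | intermediate
6 | (4S,7E)-8-iodo-3,3,7-trimethylocta-1,7-dien-4-ol | I/C=C(C)/CC[C@H](O)C(C)(C)C=C | intermediate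
7 | (4S,7E)-2,8-diiodo-3,3,7-trimethyl-1-(phenylsulfonyl)oct-7-en-4-ol (both C2 epimers) | I/C=C(C)/CC[C@H](O)C(C)(C)C(I)CS(=O)(=O)c1ccccc1 | intermediate
8 | (1E,4S,7E)-8-iodo-3,3,7-trimethyl-1-(phenylsulfonyl)octa-1,7-dien-4-ol | I/C=C(C)/CC[C@H](O)C(C)(C)/C=C/S(=O)(=O)c1ccccc1 | intermediate
9 | (1E,4S,7E)-9-ethoxy-3,3,7-trimethyl-1-(phenylsulfonyl)deca-1,7,9-trien-4-ol | C=C(OCC)/C=C(C)/CC[C@H](O)C(C)(C)/C=C/S(=O)(=O)c1ccccc1 | intermediate
10 | (3E,7S,9E)-7-hydroxy-4,8,8-trimethyl-10-(phenylsulfonyl)deca-3,9-dien-2-one | CC(=O)/C=C(C)/CC[C@H](O)C(C)(C)/C=C/S(=O)(=O)c1ccccc1 | intermediate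
11 | (3E,7S,9E)-4,8,8-trimethyl-10-(phenylsulfonyl)-2,7-bis(triethylsilyloxy)deca-1,3,9-triene | C=C(O[Si](CC)(CC)CC)/C=C(C)/CC[C@H](O[Si](CC)(CC)CC)C(C)(C)/C=C/S(=O)(=O)c1ccccc1 | intermediate
12 | 6α-(phenylsulfonyl)-3β,8-bis(triethylsilyloxy)-11,12-dinordrim-8-ene | CC[Si](CC)(CC)OC1=C[C@@]2(C)CC[C@H](O[Si](CC)(CC)CC)C(C)(C)[C@@H]2[C@@H](S(=O)(=O)c2ccccc2)C1 | intermediate
13 | 3β,8-bis(triethylsilyloxy)-11,12-dinordrim-8-ene | CC[Si](CC)(CC)OC1=C[C@@]2(C)CC[C@H](O[Si](CC)(CC)CC)C(C)(C)[C@@H]2CC1 | intermediate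
14 | 2,5-dimethoxyterephthalaldehyde | COc1cc(C=O)c(OC)cc1C=O | starting material
15 | 2-hydroxy-5-methoxyterephthalaldehyde | O=Cc1cc(OC)c(C=O)cc1O | intermediate
16 | 2-hydroxy-4-(hydroxymethyl)-5-methoxybenzaldehyde | O=Cc1cc(OC)c(CO)cc1O | intermediate
17 | 5-methoxy-2-(triisopropylsilyloxy)-4-[(triisopropylsilyloxy)methyl]benzaldehyde | O=Cc1cc(OC)c(CO[Si](C(C)C)(C(C)C)C(C)C)cc1O[Si](C(C)C)(C(C)C)C(C)C | intermediate
18 | {5-methoxy-2-(triisopropylsilyloxy)-4-[(triisopropylsilyloxy)methyl]phenyl}methanol | OCc1cc(OC)c(CO[Si](C(C)C)(C(C)C)C(C)C)cc1O[Si](C(C)C)(C(C)C)C(C)C | intermediate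
19 | 1-(bromomethyl)-5-methoxy-2-(triisopropylsilyloxy)-4-[(triisopropylsilyloxy)methyl]benzene | BrCc1cc(OC)c(CO[Si](C(C)C)(C(C)C)C(C)C)cc1O[Si](C(C)C)(C(C)C)C(C)C | intermediate
20 | lithium Δ8(9)-enolate of 3β-(triethylsilyloxy)-11,12-dinordriman-8-one | [Li]OC1=C[C@@]2(C)CC[C@H](O[Si](CC)(CC)CC)C(C)(C)[C@@H]2CC1 | intermediate
21 | 11-Ar-3β-(triethylsilyloxy)-12-nor-9-epi-driman-8-one (9α-CH2Ar) | O=C1CC[C@H]2C(C)(C)[C@@H](O[Si](CC)(CC)CC)CC[C@]2(C)[C@@H]1Cc1cc(OC)c(CO[Si](C(C)C)(C(C)C)C(C)C)cc1O[Si](C(C)C)(C(C)C)C(C)C | intermediate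
22 | 11-Ar-3β-(triethylsilyloxy)-12-nordriman-8-one (9β-CH2Ar) | O=C1CC[C@H]2C(C)(C)[C@@H](O[Si](CC)(CC)CC)CC[C@]2(C)[C@H]1Cc1cc(OC)c(CO[Si](C(C)C)(C(C)C)C(C)C)cc1O[Si](C(C)C)(C(C)C)C(C)C | intermediate
23 | 11-Ar-3β-(triethylsilyloxy)drim-8(12)-ene | C=C1CC[C@H]2C(C)(C)[C@@H](O[Si](CC)(CC)CC)CC[C@]2(C)[C@H]1Cc1cc(OC)c(CO[Si](C(C)C)(C(C)C)C(C)C)cc1O[Si](C(C)C)(C(C)C)C(C)C | intermediate
24 | 11-Ar-drim-8(12)-en-3β-ol | C=C1CC[C@H]2C(C)(C)[C@@H](O)CC[C@]2(C)[C@H]1Cc1cc(OC)c(CO[Si](C(C)C)(C(C)C)C(C)C)cc1O[Si](C(C)C)(C(C)C)C(C)C | intermediate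
25 | 11-Ar-drim-8(12)-en-3-one | C=C1CC[C@H]2C(C)(C)C(=O)CC[C@]2(C)[C@H]1Cc1cc(OC)c(CO[Si](C(C)C)(C(C)C)C(C)C)cc1O[Si](C(C)C)(C(C)C)C(C)C | intermediate
26 | 11-Ar-drim-8(12)-en-3α-ol | C=C1CC[C@H]2C(C)(C)[C@H](O)CC[C@]2(C)[C@H]1Cc1cc(OC)c(CO[Si](C(C)C)(C(C)C)C(C)C)cc1O[Si](C(C)C)(C(C)C)C(C)C | intermediate
27 | 11-[2-hydroxy-4-(hydroxymethyl)-5-methoxyphenyl]drim-8(12)-en-3α-ol | C=C1CC[C@H]2C(C)(C)[C@H](O)CC[C@]2(C)[C@H]1Cc1cc(OC)c(CO)cc1O | intermediate
28 | 2-(3α-hydroxydrim-8(12)-en-11-yl)-5-(hydroxymethyl)-4,4-dimethoxycyclohexa-2,5-dien-1-one | C=C1CC[C@H]2C(C)(C)[C@H](O)CC[C@]2(C)[C@H]1CC1=CC(OC)(OC)C(CO)=CC1=O | intermediate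
29 | (1S,6R)-1-(3α-hydroxydrim-8(12)-en-11-yl)-4-(hydroxymethyl)-5,5-dimethoxy-7-oxabicyclo[4.1.0]hept-3-en-2-one | C=C1CC[C@H]2C(C)(C)[C@H](O)CC[C@]2(C)[C@H]1C[C@]12O[C@H]1C(OC)(OC)C(CO)=CC2=O | intermediate
30 | (1S,6R)-1-(3α-hydroxydrim-8(12)-en-11-yl)-4-(hydroxymethyl)-7-oxabicyclo[4.1.0]hept-3-ene-2,5-dione | C=C1CC[C@H]2C(C)(C)[C@H](O)CC[C@]2(C)[C@H]1C[C@]12O[C@H]1C(=O)C(CO)=CC2=O | intermediate
31 | (1S,5R,6S)-5-hydroxy-1-(3α-hydroxydrim-8(12)-en-11-yl)-4-(hydroxymethyl)-7-oxabicyclo[4.1.0]hept-3-en-2-one | C=C1CC[C@H]2C(C)(C)[C@H](O)CC[C@]2(C)[C@H]1C[C@]12O[C@H]1[C@H](O)C(CO)=CC2=O | intermediate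
32 | (S)-3-hydroxybutanoic acid | OC(=O)C[C@H](C)O | starting material
33 | tert-butyldimethylsilyl (S)-3-(tert-butyldimethylsilyloxy)butanoate | CC(C)(C)[Si](C)(C)OC(=O)C[C@H](C)O[Si](C)(C)C(C)(C)C | intermediate
34 | (S)-3-(tert-butyldimethylsilyloxy)butanoic acid | OC(=O)C[C@H](C)O[Si](C)(C)C(C)(C)C | intermediate
35 | O-TBS-neomacrophorin III | C=C1CC[C@H]2C(C)(C)[C@H](O)CC[C@]2(C)[C@H]1C[C@]12O[C@H]1[C@H](O)C(COC(=O)C[C@H](C)O[Si](C)(C)C(C)(C)C)=CC2=O | intermediate
36 | neomacrophorin III | C=C1CC[C@H]2C(C)(C)[C@H](O)CC[C@]2(C)[C@H]1C[C@]12O[C@H]1[C@H](O)C(COC(=O)C[C@H](C)O)=CC2=O | target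

**Totals.** 26 steps in all. The longest linear sequence is 20 steps (1–8, 14–23, 25, 26).

**Steps most likely to fail**

1. Step 7. The cycloaddition may stall or lose selectivity: the diene with its inside methyl can undergo [1,5]-hydrogen shift at 150 °C, and endo/exo and π-facial discrimination may be too low. The fallback changes the dienophile activation, its installation and its removal. Setting out from 6, radical nitration of the terminal alkene (AgNO2, TEMPO, DCE, 70 °C) should give the (E)-nitroalkene F1. Stille coupling and hydrolysis as in step 5 lead through the nitro ethoxydiene F2 to the nitro enone F3, which is silylated (TESOTf, 2,6-di-tert-butyl-4-methylpyridine, −78 °C) to the nitro triene F4. The nitroalkene Diels–Alder reaction should run at 60–80 °C with a strong endo preference to give the nitro cycloadduct F5, and radical denitration (Bu3SnH, AIBN, PhMe, 110 °C) comes back to the route at 13.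

2. Step 21. The tartrate aggregate may give poor face selection or low conversion at the hindered α-alkylated olefin, and the free C3 hydroxyl may disturb the sodium alkoxide network. The fallback replaces hydroxyl direction by ion-pair control. From 28 the primary alcohol is silylated (TBSCl, imidazole, DMF) to the dienone silyl ether F6, which is epoxidised under chiral phase-transfer conditions (N-benzylcinchonidinium chloride or its pseudoenantiomer, t-BuOOH, aq. NaOH, PhMe) to the epoxide silyl ether F7. HF·pyridine then comes back to the route at 29.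

3. Step 23. Hydride may arrive anti to the epoxide oxygen and give the syn alcohol, or the wrong carbonyl may be reduced. The fallback accepts the syn alcohol and inverts it. From 30, hydroxyl-directed reduction with Me4NBH(OAc)3 (MeCN–AcOH, −20 °C) should give the syn diol F8. Acylation with 34 as in step 25 gives the syn ester F9, Mitsunobu inversion (PPh3, DIAD, HCO2H) gives the inverted formate F10, and selective formate methanolysis (NaHCO3, MeOH, 0 °C) comes back to the route at 35.

**Further compounds**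

F1 | step 7 | (1E,4S,7E)-8-iodo-3,3,7-trimethyl-1-nitroocta-1,7-dien-4-ol | I/C=C(C)/CC[C@H](O)C(C)(C)/C=C/[N+](=O)[O-]
F2 | step 7 | (1E,4S,7E)-9-ethoxy-3,3,7-trimethyl-1-nitrodeca-1,7,9-trien-4-ol | C=C(OCC)/C=C(C)/CC[C@H](O)C(C)(C)/C=C/[N+](=O)[O-]
F3 | step 7 | (3E,7S,9E)-7-hydroxy-4,8,8-trimethyl-10-nitrodeca-3,9-dien-2-one | CC(=O)/C=C(C)/CC[C@H](O)C(C)(C)/C=C/[N+](=O)[O-]
F4 | step 7 | (3E,7S,9E)-4,8,8-trimethyl-10-nitro-2,7-bis(triethylsilyloxy)deca-1,3,9-triene | C=C(O[Si](CC)(CC)CC)/C=C(C)/CC[C@H](O[Si](CC)(CC)CC)C(C)(C)/C=C/[N+](=O)[O-]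
F5 | step 7 | 6α-nitro-3β,8-bis(triethylsilyloxy)-11,12-dinordrim-8-ene | CC[Si](CC)(CC)OC1=C[C@@]2(C)CC[C@H](O[Si](CC)(CC)CC)C(C)(C)[C@@H]2[C@@H]([N+](=O)[O-])C1
F6 | step 21 | 5-[(tert-butyldimethylsilyloxy)methyl]-2-(3α-hydroxydrim-8(12)-en-11-yl)-4,4-dimethoxycyclohexa-2,5-dien-1-one | C=C1CC[C@H]2C(C)(C)[C@H](O)CC[C@]2(C)[C@H]1CC1=CC(OC)(OC)C(CO[Si](C)(C)C(C)(C)C)=CC1=O
F7 | step 21 | (1S,6R)-4-[(tert-butyldimethylsilyloxy)methyl]-1-(3α-hydroxydrim-8(12)-en-11-yl)-5,5-dimethoxy-7-oxabicyclo[4.1.0]hept-3-en-2-one | C=C1CC[C@H]2C(C)(C)[C@H](O)CC[C@]2(C)[C@H]1C[C@]12O[C@H]1C(OC)(OC)C(CO[Si](C)(C)C(C)(C)C)=CC2=O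
F8 | step 23 | (1S,5S,6S)-5-hydroxy-1-(3α-hydroxydrim-8(12)-en-11-yl)-4-(hydroxymethyl)-7-oxabicyclo[4.1.0]hept-3-en-2-one (C5 epimer of 31) | C=C1CC[C@H]2C(C)(C)[C@H](O)CC[C@]2(C)[C@H]1C[C@]12O[C@H]1[C@@H](O)C(CO)=CC2=O
F9 | step 23 | C5 epimer of 35 (hydroxyl syn to the epoxide) | C=C1CC[C@H]2C(C)(C)[C@H](O)CC[C@]2(C)[C@H]1C[C@]12O[C@H]1[C@@H](O)C(COC(=O)C[C@H](C)O[Si](C)(C)C(C)(C)C)=CC2=O
F10 | step 23 | C5 formate of 35 | C=C1CC[C@H]2C(C)(C)[C@H](O)CC[C@]2(C)[C@H]1C[C@]12O[C@H]1[C@H](OC=O)C(COC(=O)C[C@H](C)O[Si](C)(C)C(C)(C)C)=CC2=O
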